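The product after 120 s stands at 10.4 mM in the south-east run, 31.9 mM in the west run and 63.8 mM in the north run, for [substrate] charged at 0.014 M, 0.051 M and 0.21 M. You are about to repeat this catalyst at other charges.

| flask | substrate | reagent | free catalyst | added ligand | remark | time |
|---|---|---|---|---|---|---|
| south-east | 0.014 M | 0.15 M | 10 mM | 9.2 mM | run made earlier |  |
| west | 0.051 M | 0.15 M | 10 mM | 9.2 mM | run made earlier |  |
| north | 0.21 M | 0.15 M | 10 mM | 9.2 mM | run made earlier |  |
| ash | 0.012 M | 0.150 M | 10 mM | 9.2 mM |  | 2.0 min |
| birch | 0.025 M | 0.150 M | 10 mM | 9.2 mM |  | 2.0 min |
| elm | 0.050 M | 0.150 M | 10 mM | 9.2 mM |  | 2.0 min |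
| oak | 0.10 M | 0.150 M | 10 mM | 9.2 mM |  | 2.0 min |
| cedar | 0.20 M | 0.150 M | 10 mM | 9.2 mM |  | 2.0 min |

| run | time / s | product / % |
|---|---|---|
| south-east | 25.0 | 16.6 |
| south-east | 50.0 | 38.5 |
| south-east | 80.0 | 57.7 |
| south-east | 90.0 | 62.8 |
| south-east | 120 | 74.5 |
| west | 10.0 | 3.1 |
| west | 30.0 | 18.1 |
| west | 60.0 | 35.9 |
| west | 80.0 | 46.6 |
| west | 120 | 62.5 |
| north | 10.0 | 2.2 |
| north | 20.0 | 5.5 |
| north | 30.0 | 8.3 |
| north | 60.0 | 17.2 |
| north | 120 | 30.4 |

(scatter of a reading: 0.5 percentage points)

- steps thought possible: substrate + free catalyst -> catalyst intermediate A; free catalyst + added ligand <-> idle complex; reagent + catalyst intermediate A -> catalyst intermediate B; catalyst intermediate B <-> free catalyst + product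
- "hardly changes" means that all values lie within two and a half points (for a concentration: within two and a half percent of the largest)

- amount of product at the end, in percent of the substrate charged for ash, birch, elm, oak, cedar, in this order
- how the row runs (falls all the way / hardly changes / rises all the way / rises, then falls / falls, then rises)

Solve the two ends, then join them. Suppose that at a small charge, with reagent, catalyst and added ligand as in these runs, the substrate decays first-order, so time goes as a constant τ times the negative logarithm of the fraction left. Suppose too that at a large charge the product grows at a steady speed V, so time goes as product made over V. Add the two terms and put in the south-east and north runs. That gives τ = 76.8 s and V = 0.693 mM s⁻¹. Their product is the crossover charge, the [substrate] at which the two terms weigh equally at the start (the Michaelis constant of this round): 53.2 mM.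

But two runs always give two numbers, so this proves nothing yet. The west run is the test. The join says it needs 121 s for its product, and it took 120 s.

A second doubt concerns cedar, where [reagent] is below [substrate]. Reagent is the limiting reagent there, and it caps the product at 75.0% of the substrate charged. Yet the north run, charged much the same, made 63.8 mM in this time, less than the 0.15 M of reagent it held, so the cap should stay out of reach by the asked time.

My reckoning is the time to half conversion, which is τ times 0.693 plus half the charge over V. It comes to 61.9 s for ash, 125 s for oak and 198 s for cedar. So the row should fall, and oak should end narrowly short of half, its time being longer than 2.0 min.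

The forecast gives 75.5%, 70%, 63%, 48.5% and 32%, and the row falls all the way: “Percent conversion therefore falls steadily with loading.”

The flasks give 74.9%, 70.9%, 63.0%, 49.1% and 32.0%, and the row falls all the way.

    substrate + free catalyst → catalyst intermediate A (k = 1.91 L mol⁻¹ s⁻¹)
    free catalyst + added ligand ⇌ idle complex, settled at all times (K = 40.8 L mol⁻¹)
    reagent + catalyst intermediate A → catalyst intermediate B (k = 0.719 L mol⁻¹ s⁻¹)
    catalyst intermediate B ⇌ free catalyst + product (K = 0.360 M, k = 0.790 s⁻¹)

Hold [substrate] against the crossover charge read off the runs, 53.2 mM: in ash at 1.00 min that ratio is 0.102, and catalyst intermediate A stands to free catalyst as 0.112, while in elm at 1.00 min the two are 0.535 and 0.606. In cedar at 2.00 min, each free catalyst is taken up by substrate at 0.245 s⁻¹, faster than reagent takes up each catalyst intermediate A at 0.0613 s⁻¹, and catalyst intermediate A, the resting state there, holds 68.4% of the catalyst against 17.2% free.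

All runs come from a simulation with made-up constants, and the scatter is random.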